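**Plan**

- Cuts, in retrosynthetic order: the aryl O–SO3 bond; in ring A the bond between the methyl/homoprenyl quaternary carbon and the CH that carries the two-carbon link (epoxide opened by an allylsilane); the alkene joining that acyclic chain to the octalin acetaldehyde (Horner–Wadsworth–Emmons); in ring C the bond from the ring-fusion alkene carbon to the methyl/arylmethyl quaternary carbon (reductive Heck); the side-chain bond at C2 of ring B (aldol).
- Feature used: the ring-C quaternary carbon (CH3, CH2–aryl) sits on a carbon of the tetrasubstituted ring-fusion alkene, and its CH2–aryl arm has no hydrogen on the ring-side neighbour. That is what a 6-exo insertion of a ring-B alkenylpalladium into a trisubstituted styrene leaves after hydride capture.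
- Forward order: ring B from 3-methylcyclohexenone (conjugate vinylation, aldol with an aryl pentenal, conjugate reduction–triflation), ring C by the Heck closure, vinyl to aldehyde, chain joined with a geraniol-derived epoxy ketophosphonate, ring A closed last, then sulfation of the single free phenol and desilylation.
- Stereochemistry: ring-B quaternary carbon from a copper-catalysed asymmetric conjugate addition; ring-C methine from a Sharpless kinetic resolution relayed by a chair Eschenmoser–Claisen rearrangement; ring-C quaternary carbon from that methine in the Heck step; ring A from Sharpless epoxidation of geraniol (carbinol kept, quaternary carbon by inversion) and the chair closure of a Z allylsilane (methine).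
- The hydroquinone is carried as its 2-O-triisopropylsilyl/5-O-methoxymethyl diether, so only the 5-oxygen can take the sulfate.

Key step: step 11

Assumption: the sulfate monoester is drawn as the free acid, as in the target; it would be stored as its sodium salt and the acid form released only by the brief cold acidification at the end of the last step.

Notation: Ar = 5-(methoxymethoxy)-2-[(triisopropylsilyl)oxy]phenyl. "Octalin unit" = (1R,2S,5R)-1-(arylmethyl)-1,2,5-trimethyl-1,2,3,4,5,6,7,8-octahydronaphthalen-5-yl with the C4a=C8a alkene; the aryl group is Ar unless stated otherwise.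

**Route**

Step 1
Reactants: 1 2,5-dihydroxybenzaldehyde
Product: 2 2-hydroxy-5-(methoxymethoxy)benzaldehyde
Conditions: MeOCH2Cl (1.05 equiv), i-Pr2NEt, CH2Cl2, 0 °C
Reagents that add atoms: chloromethyl methyl ether, COCCl
Why: O-alkylation of the phenol that is not held in the hydrogen bond to the aldehyde, so the 5-hydroxyl should react first (Williamson-type acetal formation).

Step 2
Reactants: 2 2-hydroxy-5-(methoxymethoxy)benzaldehyde
Product: 3 5-(methoxymethoxy)-2-[(triisopropylsilyl)oxy]benzaldehyde (ArCHO)
Conditions: i-Pr3SiCl, imidazole, DMF, 40 °C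
Reagents that add atoms: chlorotriisopropylsilane, CC(C)[Si](Cl)(C(C)C)C(C)C
Why: Silylation of the remaining phenol; the bulky aryl silyl ether should survive organolithiums, hydrides, formate and a short exposure to Lewis acid at low temperature, and falls to fluoride in the last step.

Step 3
Reactants: 4 (E)-2-bromobut-2-ene; 3 ArCHO
Product: 6 racemic (E)-1-Ar-2-methylbut-2-en-1-ol, via (Z)-but-2-en-2-yllithium 5 (not isolated)
Conditions: 4, t-BuLi (2 equiv), Et2O, −78 °C; then 3, −78 °C; AcOH, −78 °C
Reagents that add atoms: none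
Why: Bromine–lithium exchange with retention of alkene geometry followed by 1,2-addition to the aldehyde; the cold acidic quench should forestall silyl migration from the phenol oxygen to the new alkoxide.

Step 4
Reactants: 6 racemic (E)-1-Ar-2-methylbut-2-en-1-ol
Product: 7 (R,E)-1-Ar-2-methylbut-2-en-1-ol
Conditions: Ti(OiPr)4 (10 mol %), D-(−)-diisopropyl tartrate (15 mol %), t-BuOOH (0.6 equiv), 4 Å molecular sieves, CH2Cl2, −20 °C
Reagents that add atoms: none
Why: Sharpless kinetic resolution of a secondary allylic alcohol: with the D-tartrate the S enantiomer should be epoxidised fast, and the R alcohol, which carries the configuration needed for the chirality transfer of step 5, is recovered.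

Step 5
Reactants: 7 (R,E)-1-Ar-2-methylbut-2-en-1-ol
Product: 9 (S,E)-5-Ar-N,N,3,4-tetramethylpent-4-enamide, via O-allyl ketene aminal 8 (not isolated)
Conditions: MeC(OMe)2NMe2 (4 equiv), xylene, 140 °C
Reagents that add atoms: N,N-dimethylacetamide dimethyl acetal, COC(C)(OC)N(C)C
Why: Eschenmoser–Claisen rearrangement through a chair transition state with the aryl group equatorial, which should give the E trisubstituted styrene and move the carbinol configuration suprafacially onto the new methyl-bearing carbon (S).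

Step 6
Reactants: 9 (S,E)-5-Ar-N,N,3,4-tetramethylpent-4-enamide
Product: 10 (S,E)-5-Ar-3,4-dimethylpent-4-enal
Conditions: Cp2Zr(H)Cl (1.5 equiv), THF, rt
Reagents that add atoms: none
Why: Hydrozirconation of the tertiary amide carbonyl gives a stable zirconium hemiaminal that releases the aldehyde on work-up without over-reduction; the stereocentre is β to the carbonyl and cannot epimerise.

Step 7
Reactants: 11 3-methylcyclohex-2-en-1-one
Product: 13 trimethylsilyl enol ether (C1=C2) of (S)-3-methyl-3-vinylcyclohexanone, via dimethylaluminium enolate 12 (not isolated)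
Conditions: CH2=CHMgBr, Me2AlCl, Et2O, 0 °C; then 11, copper thiophene-2-carboxylate Cu(O2CC4H3S) (5 mol %), SimplePhos-type phosphinamine Ph2P–N[CH(CH3)(2-naphthyl)]2 (5.5 mol %, antipode giving the 3S ketone series), Et2O, −30 °C; Me3SiOTf, −30 to 0 °C
Reagents that add atoms: dimethyl(vinyl)aluminium, C=C[Al](C)C (made from vinylmagnesium bromide, C=C[Mg]Br, and Me2AlCl, C[Al](C)Cl); trimethylsilyl trifluoromethanesulfonate, C[Si](C)(C)OS(=O)(=O)C(F)(F)F
Why: Copper-catalysed asymmetric conjugate addition of an alkenylaluminium to a β-substituted cyclohexenone, in which the chiral ligand selects the enone face and so sets the ring-B quaternary carbon, followed by O-silylation of the aluminium enolate, which fixes the enol double bond toward the quaternary carbon.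

Step 8
Reactants: 13 trimethylsilyl enol ether of (S)-3-methyl-3-vinylcyclohexanone; 10 (S,E)-5-Ar-3,4-dimethylpent-4-enal
Product: 15 aldol adduct 2-[(3S,E)-5-Ar-1-hydroxy-3,4-dimethylpent-4-en-1-yl]-3-methyl-3-vinylcyclohexanone (epimers at C2 and carbinol), via lithium enolate 14 (not isolated)
Conditions: MeLi (0.98 equiv), THF, 0 °C; then 10, −78 °C; AcOH, −78 °C
Reagents that add atoms: none
Why: Cleavage of the silyl enol ether gives the regiodefined lithium enolate, which should add to the aldehyde at the carbon next to the quaternary centre (aldol addition); the two new stereocentres are erased in steps 9 and 10.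

Step 9
Reactants: 15 aldol adduct
Product: 17 2-[(3S,E)-5-Ar-3,4-dimethylpent-4-en-1-ylidene]-3-methyl-3-vinylcyclohexanone, via methanesulfonate 16 (not isolated)
Conditions: MsCl, Et3N, CH2Cl2, 0 °C; then DBU, rt
Reagents that add atoms: none
Why: Mesylation and E1cB elimination of the β-hydroxy ketone; the double bond can only form exocyclic to C2 because C3 is quaternary, and its geometry is irrelevant to the next step.

Step 10
Reactants: 17 exocyclic enone
Product: 19 (R)-2-[(S,E)-5-Ar-3,4-dimethylpent-4-en-1-yl]-3-methyl-3-vinylcyclohex-1-en-1-yl trifluoromethanesulfonate, via lithium enolate 18 (not isolated)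
Conditions: LiBH(s-Bu)3, THF, −78 °C; then PhNTf2, −78 °C to rt
Reagents that add atoms: N-phenylbis(trifluoromethanesulfonimide), O=S(=O)(N(c1ccccc1)S(=O)(=O)C(F)(F)F)C(F)(F)F
Why: Conjugate reduction of the s-cis exocyclic enone by the bulky borohydride should give only the tetrasubstituted enolate, which is trapped on oxygen by the triflimide (conjugate reduction–triflation).

Step 11
Reactants: 19 ring-B enol triflate with the styrenyl side chain
Product: 20 (1R,2S,5R)-1-(Ar-methyl)-1,2,5-trimethyl-5-vinyl-1,2,3,4,5,6,7,8-octahydronaphthalene (C4a=C8a alkene; C1 and C2 methyl groups cis)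
Conditions: Pd(OAc)2 (10 mol %), (R)-BINAP (12 mol %), HCO2Na (2 equiv, in portions), DMF, 70 °C
Reagents that add atoms: none
Why: Zerovalent palladium formed from Pd(OAc)2 and the bisphosphine inserts into the C–OTf bond, the cationic alkenylpalladium adds syn across the tethered trisubstituted styrene with C–C bond formation at the methyl-bearing alkene carbon, and the neopentyl benzylic alkylpalladium, which has a quaternary carbon on one side and the arene on the other and hence no β-hydrogen, is captured by formate, which loses CO2 and hands over hydride for reductive elimination. The closest known reaction type is the intramolecular reductive Heck cyclization of alkenyl triflates onto trisubstituted alkenes that builds quaternary carbons. Ring C closes in the 6-exo-trig mode. The new quaternary stereocentre is controlled by the adjacent (S)-methine: in the chair-like, eclipsed transition state its methyl group lies equatorial and the exocyclic alkene carbon pseudo-equatorial, so the two ring-C methyl groups should end cis, the E alkene geometry keeping A(1,3) strain low in that arrangement, and (R)-BINAP is taken as the matched ligand (its antipode is the control experiment). The step needs alkene-face selectivity and an insertion that outruns hydride capture; the first is secured by the methine stereocentre with the ligand, the second by adding the formate in portions. The vinyl group and the ring-B quaternary carbon are spectators, since insertion into the vinyl group would need a 4-exo or 5-endo closure.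

Step 12
Reactants: 20 vinyl octalin
Product: 22 2-(octalin unit)ethanol, via B-alkyl-9-BBN adduct 21 (not isolated)
Conditions: 9-BBN, THF, rt; then aq NaOH, H2O2, 0 °C
Reagents that add atoms: hydrogen peroxide, OO
Why: Anti-Markovnikov hydroboration–oxidation; 9-BBN should react only with the monosubstituted vinyl group and leave the tetrasubstituted ring-fusion alkene alone.

Step 13
Reactants: 22 2-(octalin unit)ethanol
Product: 23 (octalin unit)acetaldehyde
Conditions: Dess–Martin periodinane, CH2Cl2, 0 °C to rt
Reagents that add atoms: none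
Why: Neutral oxidation of the primary alcohol with a hypervalent iodine reagent; the α-carbon is a CH2 next to a quaternary carbon, so nothing can epimerise.

Step 14
Reactants: 24 geraniol
Product: 25 (2S,3S)-2,3-epoxygeraniol
Conditions: Ti(OiPr)4 (5 mol %), L-(+)-diethyl tartrate (7.5 mol %), t-BuOOH, 4 Å molecular sieves, CH2Cl2, −20 °C
Reagents that add atoms: tert-butyl hydroperoxide, CC(C)(C)OO
Why: Sharpless asymmetric epoxidation; the L-tartrate catalyst delivers oxygen only to the allylic alkene and sets both epoxide carbons (2S,3S), the source of the ring-A carbinol and quaternary carbon.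

Step 15
Reactants: 25 (2S,3S)-2,3-epoxygeraniol
Product: 26 (2R,3S)-2-(iodomethyl)-3-methyl-3-(4-methylpent-3-en-1-yl)oxirane
Conditions: PPh3, I2, imidazole, CH2Cl2, 0 °C
Reagents that add atoms: iodine, [I][I]
Why: Appel-type iodination of the primary alcohol through its alkoxyphosphonium salt; the imidazole buffer should keep the epoxide closed (the descriptor at C2 changes by the sequence rule only).

Step 16
Reactants: 27 dimethyl (2-oxopropyl)phosphonate; 26 epoxy iodide
Product: 29 dimethyl {4-[(2S,3S)-3-methyl-3-(4-methylpent-3-en-1-yl)oxiran-2-yl]-2-oxobutyl}phosphonate, via sodium lithium dianion 28 (not isolated)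
Conditions: NaH, THF, 0 °C; n-BuLi, 0 °C; then 26, −78 to 0 °C; AcOH
Reagents that add atoms: none
Why: γ-Alkylation of a β-ketophosphonate dianion: the more basic terminal carbanion displaces the primary iodide (SN2), while the hindered epoxide and the stabilised α-carbanion stay untouched.

Step 17
Reactants: 29 epoxy β-ketophosphonate; 23 (octalin unit)acetaldehyde
Product: 30 (E)-1-[(2S,3S)-3-methyl-3-(4-methylpent-3-en-1-yl)oxiran-2-yl]-6-(octalin unit)hex-4-en-3-one
Conditions: Ba(OH)2, THF/H2O (40:1), rt
Reagents that add atoms: none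
Why: Horner–Wadsworth–Emmons olefination under mild hydroxide conditions should give the E enone and join the two halves; neither partner has a base-sensitive stereocentre.

Step 18
Reactants: 30 (E)-enone
Product: 32 (Z)-enol triflate (Z)-1-(epoxide)-6-(octalin unit)hex-3-en-3-yl trifluoromethanesulfonate, via lithium Z-enolate 31 (not isolated)
Conditions: LiBH(s-Bu)3, THF, −78 °C; then N-(5-chloropyridin-2-yl)triflimide, −78 to −20 °C
Reagents that add atoms: N-(5-chloropyridin-2-yl)-N-(trifluoromethylsulfonyl)trifluoromethanesulfonamide, O=S(=O)(N(c1ccc(Cl)cn1)S(=O)(=O)C(F)(F)F)C(F)(F)F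
Why: Conjugate reduction of an acyclic E enone runs through the s-cis conformer and should therefore give the Z enolate (oxygen cis to the chain toward the octalin), which is trapped on oxygen with retention before it can attack the epoxide.

Step 19
Reactants: 32 (Z)-enol triflate
Product: 33 (Z)-allylsilane trimethyl{(Z)-2-[2-(epoxide)ethyl]-5-(octalin unit)pent-2-en-1-yl}silane
Conditions: Me3SiCH2MgCl (2 equiv), Pd(PPh3)4 (5 mol %), THF, 0 °C
Reagents that add atoms: (trimethylsilyl)methylmagnesium chloride, C[Si](C)(C)C[Mg]Cl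
Why: Kumada cross-coupling of an enol triflate, which proceeds with retention of alkene geometry; at 0 °C the trisubstituted epoxide should not be opened by the Grignard reagent.

Step 20
Reactants: 33 (Z)-allylsilane with the (2S,3S)-epoxide
Product: 34 (1S,2S,3R)-2-methyl-2-(4-methylpent-3-en-1-yl)-4-methylidene-3-[2-(octalin unit)ethyl]cyclohexan-1-ol
Conditions: BF3·OEt2 (1.2 equiv), CH2Cl2, −78 °C; aq NaHCO3
Reagents that add atoms: none
Why: Epoxide-initiated cation–olefin cyclization ended by an allylsilane: the Lewis acid opens the epoxide at its tertiary carbon as the alkene attacks from the back in a chair transition state, so inversion places the homoprenyl group trans and the methyl cis to the retained hydroxyl, the link on the Z alkene carbon takes an equatorial place and sets the ring-A methine, and loss of the silyl group leaves only the exocyclic methylene.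

Step 21
Reactants: 34 ring-A alcohol
Product: 35 tert-butyldimethylsilyl ether of 34
Conditions: t-BuMe2SiOTf, 2,6-lutidine, CH2Cl2, −78 to 0 °C
Reagents that add atoms: tert-butyldimethylsilyl trifluoromethanesulfonate, CC(C)(C)[Si](C)(C)OS(=O)(=O)C(F)(F)F
Why: Silylation of the hindered secondary alcohol with a silyl triflate, so that the phenol freed in step 22 is the only hydroxyl present at the sulfation.

Step 22
Reactants: 35 silyl ether
Product: 36 phenol (35 without the methoxymethyl group)
Conditions: ZnBr2, n-PrSH, CH2Cl2, 0 °C, 10 min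
Reagents that add atoms: none
Why: Lewis-acid-assisted thiolysis of the aryl methoxymethyl acetal; the silyl ethers and the three alkenes should not be touched in the short reaction time.

Step 23
Reactants: 36 phenol
Product: 37 sodium aryl sulfate of 36
Conditions: SO3·pyridine (5 equiv), pyridine, rt; aq NaHCO3
Reagents that add atoms: sulfur trioxide–pyridine, [O-]S(=O)(=O)[n+]1ccccc1; sodium hydrogencarbonate, [Na+].OC([O-])=O
Why: O-sulfation of the only free hydroxyl; the regiochemistry (sulfate para to the oxygen that stays free, meta to the benzylic carbon) is fixed by the two different phenol protecting groups.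

Step 24
Reactants: 37 sodium aryl sulfate
Product: 38 target CNP0426156.3
Conditions: Bu4NF, THF, 60 °C; then cold 0.1 M HCl (pH 2–3), n-BuOH extraction
Reagents that add atoms: none
Why: Fluoride cleaves the aryl triisopropylsilyl ether and the hindered secondary silyl ether, while an aryl sulfate monoester is stable to fluoride and base; the short cold acidification releases the acid form drawn for the target.

**Compound list**

1 | 2,5-dihydroxybenzaldehyde | O=Cc1cc(O)ccc1O | starting material
2 | 2-hydroxy-5-(methoxymethoxy)benzaldehyde | O=Cc1cc(OCOC)ccc1O | intermediate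
3 | 5-(methoxymethoxy)-2-[(triisopropylsilyl)oxy]benzaldehyde (ArCHO) | O=Cc1cc(OCOC)ccc1O[Si](C(C)C)(C(C)C)C(C)C | intermediate
4 | (E)-2-bromobut-2-ene (methyl groups cis) | C/C=C(C)/Br | starting material
5 | (Z)-but-2-en-2-yllithium | C/C=C(C)/[Li] | intermediate
6 | racemic (E)-1-Ar-2-methylbut-2-en-1-ol | C/C=C(C)/C(O)c1cc(OCOC)ccc1O[Si](C(C)C)(C(C)C)C(C)C | intermediate
7 | (R,E)-1-Ar-2-methylbut-2-en-1-ol | C/C=C(C)/[C@@H](O)c1cc(OCOC)ccc1O[Si](C(C)C)(C(C)C)C(C)C | intermediate
8 | (R,E)-1-Ar-2-methylbut-2-en-1-yl 1-(dimethylamino)vinyl ether (O-allyl ketene aminal) | C/C=C(C)/[C@@H](OC(=C)N(C)C)c1cc(OCOC)ccc1O[Si](C(C)C)(C(C)C)C(C)C | intermediate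
9 | (S,E)-5-Ar-N,N,3,4-tetramethylpent-4-enamide | CN(C)C(=O)C[C@H](C)/C(C)=C/c1cc(OCOC)ccc1O[Si](C(C)C)(C(C)C)C(C)C | intermediate
10 | (S,E)-5-Ar-3,4-dimethylpent-4-enal | O=CC[C@H](C)/C(C)=C/c1cc(OCOC)ccc1O[Si](C(C)C)(C(C)C)C(C)C | intermediate
11 | 3-methylcyclohex-2-en-1-one | CC1=CC(=O)CCC1 | starting material
12 | dimethylaluminium enolate (C1=C2) of (S)-3-methyl-3-vinylcyclohexanone | C=C[C@@]1(C)CCCC(O[Al](C)C)=C1 | intermediate
13 | trimethylsilyl enol ether (C1=C2) of (S)-3-methyl-3-vinylcyclohexanone; (R)-trimethyl[(3-methyl-3-vinylcyclohex-1-en-1-yl)oxy]silane | C=C[C@@]1(C)CCCC(O[Si](C)(C)C)=C1 | intermediate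
14 | lithium enolate (C1=C2) of (S)-3-methyl-3-vinylcyclohexanone | C=C[C@@]1(C)CCCC(O[Li])=C1 | intermediate
15 | 2-[(3S,E)-5-Ar-1-hydroxy-3,4-dimethylpent-4-en-1-yl]-3-methyl-3-vinylcyclohexanone, ring quaternary carbon as in 13, epimers at C2 and at the carbinol | C=C[C@@]1(C)CCCC(=O)C1C(O)C[C@H](C)/C(C)=C/c1cc(OCOC)ccc1O[Si](C(C)C)(C(C)C)C(C)C | intermediate
16 | methanesulfonate of 15 | C=C[C@@]1(C)CCCC(=O)C1C(OS(C)(=O)=O)C[C@H](C)/C(C)=C/c1cc(OCOC)ccc1O[Si](C(C)C)(C(C)C)C(C)C | intermediate
17 | 2-[(3S,E)-5-Ar-3,4-dimethylpent-4-en-1-ylidene]-3-methyl-3-vinylcyclohexanone, ring quaternary carbon as in 13, exocyclic alkene geometry not fixed | C=C[C@@]1(C)CCCC(=O)C1=CC[C@H](C)/C(C)=C/c1cc(OCOC)ccc1O[Si](C(C)C)(C(C)C)C(C)C | intermediate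
18 | lithium 2-[(S,E)-5-Ar-3,4-dimethylpent-4-en-1-yl]-3-methyl-3-vinylcyclohex-1-en-1-olate | C=C[C@@]1(C)CCCC(O[Li])=C1CC[C@H](C)/C(C)=C/c1cc(OCOC)ccc1O[Si](C(C)C)(C(C)C)C(C)C | intermediate
19 | (R)-2-[(S,E)-5-Ar-3,4-dimethylpent-4-en-1-yl]-3-methyl-3-vinylcyclohex-1-en-1-yl trifluoromethanesulfonate | C=C[C@@]1(C)CCCC(OS(=O)(=O)C(F)(F)F)=C1CC[C@H](C)/C(C)=C/c1cc(OCOC)ccc1O[Si](C(C)C)(C(C)C)C(C)C | intermediate
20 | (1R,2S,5R)-1-(Ar-methyl)-1,2,5-trimethyl-5-vinyl-1,2,3,4,5,6,7,8-octahydronaphthalene, C4a=C8a alkene, C1 and C2 methyl groups cis | C=C[C@@]1(C)CCCC2=C1CC[C@H](C)[C@@]2(C)Cc1cc(OCOC)ccc1O[Si](C(C)C)(C(C)C)C(C)C | intermediate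
21 | 9-[2-(octalin unit)ethyl]-9-borabicyclo[3.3.1]nonane | B1(CC[C@@]2(C)CCCC3=C2CC[C@H](C)[C@@]3(C)Cc2cc(OCOC)ccc2O[Si](C(C)C)(C(C)C)C(C)C)C2CCCC1CCC2 | intermediate
22 | 2-(octalin unit)ethanol (20 with CH2CH2OH in place of vinyl) | OCC[C@@]1(C)CCCC2=C1CC[C@H](C)[C@@]2(C)Cc1cc(OCOC)ccc1O[Si](C(C)C)(C(C)C)C(C)C | intermediate
23 | (octalin unit)acetaldehyde (20 with CH2CHO in place of vinyl) | O=CC[C@@]1(C)CCCC2=C1CC[C@H](C)[C@@]2(C)Cc1cc(OCOC)ccc1O[Si](C(C)C)(C(C)C)C(C)C | intermediate
24 | geraniol | OC/C=C(C)/CCC=C(C)C | starting material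
25 | (2S,3S)-2,3-epoxygeraniol; [(2S,3S)-3-methyl-3-(4-methylpent-3-en-1-yl)oxiran-2-yl]methanol | OC[C@@H]1O[C@@]1(C)CCC=C(C)C | intermediate
26 | (2R,3S)-2-(iodomethyl)-3-methyl-3-(4-methylpent-3-en-1-yl)oxirane (same arrangement in space as 25) | IC[C@@H]1O[C@@]1(C)CCC=C(C)C | intermediate
27 | dimethyl (2-oxopropyl)phosphonate | CC(=O)CP(=O)(OC)OC | starting material
28 | sodium lithium 1,3-dianion of 27 | [Li+].[Na+].[CH2-]C(=O)[CH-]P(=O)(OC)OC | intermediate
29 | dimethyl {4-[(2S,3S)-3-methyl-3-(4-methylpent-3-en-1-yl)oxiran-2-yl]-2-oxobutyl}phosphonate | COP(=O)(OC)CC(=O)CC[C@@H]1O[C@@]1(C)CCC=C(C)C | intermediate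
30 | (E)-1-[(2S,3S)-3-methyl-3-(4-methylpent-3-en-1-yl)oxiran-2-yl]-6-(octalin unit)hex-4-en-3-one | O=C(/C=C/C[C@@]1(C)CCCC2=C1CC[C@H](C)[C@@]2(C)Cc1cc(OCOC)ccc1O[Si](C(C)C)(C(C)C)C(C)C)CC[C@@H]1O[C@@]1(C)CCC=C(C)C | intermediate
31 | lithium (Z)-1-(epoxide)-6-(octalin unit)hex-3-en-3-olate (oxygen cis to C5) | [Li]O/C(CC[C@@H]1O[C@@]1(C)CCC=C(C)C)=C\CC[C@@]1(C)CCCC2=C1CC[C@H](C)[C@@]2(C)Cc1cc(OCOC)ccc1O[Si](C(C)C)(C(C)C)C(C)C | intermediate
32 | (Z)-1-[(2S,3S)-epoxide]-6-(octalin unit)hex-3-en-3-yl trifluoromethanesulfonate | FC(F)(F)S(=O)(=O)O/C(CC[C@@H]1O[C@@]1(C)CCC=C(C)C)=C\CC[C@@]1(C)CCCC2=C1CC[C@H](C)[C@@]2(C)Cc1cc(OCOC)ccc1O[Si](C(C)C)(C(C)C)C(C)C | intermediate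
33 | trimethyl{(Z)-2-[2-((2S,3S)-epoxide)ethyl]-5-(octalin unit)pent-2-en-1-yl}silane (CH2Si cis to the chain toward the octalin) | C[Si](C)(C)C/C(CC[C@@H]1O[C@@]1(C)CCC=C(C)C)=C\CC[C@@]1(C)CCCC2=C1CC[C@H](C)[C@@]2(C)Cc1cc(OCOC)ccc1O[Si](C(C)C)(C(C)C)C(C)C | intermediate
34 | (1S,2S,3R)-2-methyl-2-(4-methylpent-3-en-1-yl)-4-methylidene-3-[2-(octalin unit)ethyl]cyclohexan-1-ol (hydroxyl, homoprenyl and link equatorial) | C=C1CC[C@H](O)[C@@](C)(CCC=C(C)C)[C@@H]1CC[C@@]1(C)CCCC2=C1CC[C@H](C)[C@@]2(C)Cc1cc(OCOC)ccc1O[Si](C(C)C)(C(C)C)C(C)C | intermediate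
35 | tert-butyldimethylsilyl ether of 34 | C=C1CC[C@H](O[Si](C)(C)C(C)(C)C)[C@@](C)(CCC=C(C)C)[C@@H]1CC[C@@]1(C)CCCC2=C1CC[C@H](C)[C@@]2(C)Cc1cc(OCOC)ccc1O[Si](C(C)C)(C(C)C)C(C)C | intermediate
36 | phenol: 35 with OH in place of the methoxymethoxy group (aryl = 5-hydroxy-2-[(triisopropylsilyl)oxy]phenyl) | C=C1CC[C@H](O[Si](C)(C)C(C)(C)C)[C@@](C)(CCC=C(C)C)[C@@H]1CC[C@@]1(C)CCCC2=C1CC[C@H](C)[C@@]2(C)Cc1cc(O)ccc1O[Si](C(C)C)(C(C)C)C(C)C | intermediate
37 | sodium sulfate monoester of phenol 36 | C=C1CC[C@H](O[Si](C)(C)C(C)(C)C)[C@@](C)(CCC=C(C)C)[C@@H]1CC[C@@]1(C)CCCC2=C1CC[C@H](C)[C@@]2(C)Cc1cc(OS(=O)(=O)[O-])ccc1O[Si](C(C)C)(C(C)C)C(C)C.[Na+] | intermediate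
38 | CNP0426156.3: 4-hydroxy-3-[(octalin-1-yl)methyl]phenyl hydrogen sulfate carrying the (1S,2S,3R)-ring-A alcohol on the two-carbon link | C=C1CC[C@H](O)[C@@](C)(CCC=C(C)C)[C@@H]1CC[C@@]1(C)CCCC2=C1CC[C@H](C)[C@@]2(C)Cc1cc(OS(=O)(=O)O)ccc1O | target

**Count and risks**

Total step count: 24. Longest linear sequence: 20 steps (steps 1–6, 8–13, 17–24, from 2,5-dihydroxybenzaldehyde).

Steps most likely to fail:

Step 11. Hydride transfer from formate to the alkenylpalladium may outrun the slow insertion into the hindered trisubstituted alkene (simple reduction of the triflate), or the insertion may take place on both alkene faces. The fallback closes ring C with a ketyl radical instead; it sets out from 17 and comes back at 20. Conjugate reduction of 17 with LiBH(s-Bu)3 and protonation of the enolate with methanol would give the saturated ketone F1. SmI2 with HMPA and t-BuOH in THF would turn its carbonyl into a ketyl that adds 6-exo to the methyl-bearing carbon of the styrene; the benzylic radical is reduced and protonated, giving the ring-fusion tertiary alcohol F2 with the same new C–C bond. Dehydration with SOCl2 and pyridine toward the more substituted position would then give 20.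

Step 18. 1,2-Reduction of the enone may compete with conjugate reduction, and any loss of the Z enolate geometry before triflation would be carried through as the wrong allylsilane isomer and hence the C3 epimer of ring A. The fallback fixes the alkene geometry by the order of two cross-couplings; it sets out from 20 and comes back at 33. Hydroformylation of the vinyl group with Rh(acac)(CO)2, BIPHEPHOS and CO/H2 would give the linear homologous aldehyde F3, and CBr4 with PPh3 the 1,1-dibromoalkene F4. The partner is made from 25: oxidation with SO3·pyridine, DMSO and Et3N gives the epoxy aldehyde F5, Ph3P=CH2 the vinyl epoxide F6, 9-BBN followed by NaOH/H2O2 the homologous epoxy alcohol F7, PPh3/I2/imidazole the epoxy iodide F8, and zinc dust with LiCl in THF the alkylzinc iodide F9. A Negishi coupling of F4 with F9 under PdCl2(DPEphos) should replace only the bromine trans to the chain and give the (Z)-bromoalkene F10. A second Negishi coupling with Me3SiCH2ZnCl under Pd(P(t-Bu)3)2 should replace the remaining bromine with retention and deliver 33.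

Step 20. Lewis-acid-induced isomerisation of the epoxide (hydride shift to a ketone) or protodesilylation of the allylsilane may outrun ring closure, and the aryl acetal may be cleaved by the Lewis acid. The fallback uses a stronger π-nucleophile and a ketone intermediate; it sets out from 30 and comes back at 34. 1,4-Hydrosilylation of 30 with Et3SiH and the zerovalent platinum complex Pt2[(CH2=CHSiMe2)2O]3 would give, through the s-cis enone, the (Z)-triethylsilyl enol ether F11. With BF3·OEt2 at −95 °C this enol ether should open the epoxide at the tertiary carbon with inversion, in the same chair arrangement, to give the ring-A hydroxy ketone F12. Methylenation of F12 with Ph3P=CH2 would then give 34.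

**Further compounds**

F1 | step 11 | 2-[(S,E)-5-Ar-3,4-dimethylpent-4-en-1-yl]-3-methyl-3-vinylcyclohexanone (saturated ketone, epimers at C2) | C=C[C@@]1(C)CCCC(=O)C1CC[C@H](C)/C(C)=C/c1cc(OCOC)ccc1O[Si](C(C)C)(C(C)C)C(C)C
F2 | step 11 | ring-fusion tertiary alcohol: 20 with H and OH added across the C4a=C8a alkene (OH on C8a) | C=C[C@@]1(C)CCCC2(O)C1CC[C@H](C)[C@@]2(C)Cc1cc(OCOC)ccc1O[Si](C(C)C)(C(C)C)C(C)C
F3 | step 18 | 3-(octalin unit)propanal | O=CCC[C@@]1(C)CCCC2=C1CC[C@H](C)[C@@]2(C)Cc1cc(OCOC)ccc1O[Si](C(C)C)(C(C)C)C(C)C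
F4 | step 18 | 1,1-dibromo-4-(octalin unit)but-1-ene | BrC(Br)=CCC[C@@]1(C)CCCC2=C1CC[C@H](C)[C@@]2(C)Cc1cc(OCOC)ccc1O[Si](C(C)C)(C(C)C)C(C)C
F5 | step 18 | 2,3-epoxygeranial (aldehyde of 25, same arrangement in space) | O=C[C@@H]1O[C@@]1(C)CCC=C(C)C
F6 | step 18 | vinyl epoxide: 2-methyl-2-(4-methylpent-3-en-1-yl)-3-vinyloxirane from F5 | C=C[C@@H]1O[C@@]1(C)CCC=C(C)C
F7 | step 18 | 2-[3-methyl-3-(4-methylpent-3-en-1-yl)oxiran-2-yl]ethanol from F6 | OCC[C@@H]1O[C@@]1(C)CCC=C(C)C
F8 | step 18 | 2-(2-iodoethyl)-3-methyl-3-(4-methylpent-3-en-1-yl)oxirane from F7 | ICC[C@@H]1O[C@@]1(C)CCC=C(C)C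
F9 | step 18 | alkylzinc iodide from F8 | I[Zn]CC[C@@H]1O[C@@]1(C)CCC=C(C)C
F10 | step 18 | (Z)-bromoalkene: (Z)-3-bromo-1-(epoxide)-6-(octalin unit)hex-3-ene (Br cis to the chain toward the octalin) | Br/C(CC[C@@H]1O[C@@]1(C)CCC=C(C)C)=C\CC[C@@]1(C)CCCC2=C1CC[C@H](C)[C@@]2(C)Cc1cc(OCOC)ccc1O[Si](C(C)C)(C(C)C)C(C)C
F11 | step 20 | (Z)-triethylsilyl enol ether of the ketone from 30 (silyloxy cis to the chain toward the octalin) | CC[Si](CC)(CC)O/C(CC[C@@H]1O[C@@]1(C)CCC=C(C)C)=C\CC[C@@]1(C)CCCC2=C1CC[C@H](C)[C@@]2(C)Cc1cc(OCOC)ccc1O[Si](C(C)C)(C(C)C)C(C)C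
F12 | step 20 | ring-A hydroxy ketone: 34 with C=O in place of C=CH2 | O=C1CC[C@H](O)[C@@](C)(CCC=C(C)C)[C@@H]1CC[C@@]1(C)CCCC2=C1CC[C@H](C)[C@@]2(C)Cc1cc(OCOC)ccc1O[Si](C(C)C)(C(C)C)C(C)C
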